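After 4.00 h Sunday's run still held 27.4% of its starting complex beside 7.3% of complex with one exchanged, and we read the flask from that leftover.

| flask | starting complex | incoming ligand | leaving ligand | remark | time |
|---|---|---|---|---|---|
| Sunday's | 0.050 M | 0.10 M | 0.20 M | run made earlier |  |
| Monday's | 0.075 M | 0.10 M | 0.20 M | run made earlier |  |
| flask | 0.10 M | 0.100 M | 0.200 M |  | 3.0 h |

| run | time / h | complex with one exchanged / % | complex with two exchanged / % | starting complex / % |
|---|---|---|---|---|
| Sunday's | 0.0333 | 30.1 | 4.6 | 62.7 |
| Sunday's | 0.0833 | 29.3 | 13.2 | 52.1 |
| Sunday's | 0.250 | 22.0 | 19.9 | 45.3 |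
| Sunday's | 0.500 | 18.6 | 18.5 | 40.8 |
| Sunday's | 1.33 | 14.4 | 13.0 | 35.8 |
| Sunday's | 4.00 | 7.3 | 4.6 | 27.4 |
| Monday's | 0.0333 | 26.7 | 4.5 | 65.9 |
| Monday's | 0.0833 | 27.8 | 11.7 | 56.6 |
| Monday's | 0.250 | 21.2 | 15.7 | 53.0 |
| Monday's | 0.500 | 19.2 | 15.3 | 50.9 |
| Monday's | 1.33 | 15.1 | 9.8 | 49.1 |
| Monday's | 4.00 | 10.3 | 3.3 | 41.5 |

(scatter of a reading: 1 percentage point)

- the earlier runs were read with a standard deviation of 1 percentage point
- steps thought possible: starting complex + incoming ligand <-> leaving ligand + complex with one exchanged; complex with one exchanged + incoming ligand <-> leaving ligand + complex with two exchanged; complex with two exchanged + incoming ligand <-> leaving ligand + complex with three exchanged; complex with three exchanged + incoming ligand <-> leaving ligand + complex with four exchanged; complex with two exchanged -> over-reaction product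

1. time up to 3.0 h at which complex with one exchanged stands highest, in min
2. the amount of complex with one exchanged, in percent of the starting complex charged, at that time
3. the first time at which complex with one exchanged reaches 14%, in the same percent, in min

The first step has a forward time, one over its rate constant times the incoming ligand X, and a back time, one over its rate constant times the leaving ligand L. At balance (quasi-equilibrium) the back time over the forward time is P = K·X/L, and complex with one exchanged over starting complex equals P. If we count the unread part as two exchanged, Sunday's reading shows 0.0689 M of ligand exchanged, which gives the balance constant K = 2.31, a reading with its scatter.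

In this flask each exchange lowers P while the ratio climbs, so we put the peak where they meet. As a correction we take complex with two exchanged at φ = 0.451 of complex with one exchanged, as Sunday read at 4.998 min. The meeting gives 27.1%. Both ligands start as in Sunday's run, so we expect the peak between 1.998 min and 4.998 min, and 14% near 0.599 min.

The forecast, noting that "Ligand is used up faster", gave 28% at 3.5 min and 14% at 0.6 min.

The flask gives 27.4% at 2.90 min, and 14% at 0.535 min.

    starting complex + incoming ligand ⇌ leaving ligand + complex with one exchanged (K = 2.60, k = 0.0593 M⁻¹ s⁻¹)
    complex with one exchanged + incoming ligand ⇌ leaving ligand + complex with two exchanged (K = 5.99, k = 0.0396 M⁻¹ s⁻¹)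
    complex with two exchanged + incoming ligand ⇌ leaving ligand + complex with three exchanged (K = 0.990, k = 0.248 M⁻¹ s⁻¹)
    complex with three exchanged + incoming ligand ⇌ leaving ligand + complex with four exchanged (K = 6.01, k = 0.129 M⁻¹ s⁻¹)
    complex with two exchanged → over-reaction product (k = 4.07 × 10⁻⁴ s⁻¹)

At 0.0484 h in this flask the ratio stood at 0.427, below the P of 0.494 that our read K gives. At 3.00 h it stood at 0.171, with 32.3% of over-reaction product.

With 0.80 M of leaving ligand, P starts at 0.288, and the same K and φ meet at 15.3%. The computed peak there is 16.9%.

(All runs were computed with made-up constants; scatter was added.)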